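**Assumption:** the SMILES encodes a (1′R) carbinol centre and a 5E exocyclic alkene (exocyclic Br syn to C4, anti to the ring oxygen); that isomer is the one made.

## Retrosynthetic overview

1. Target 9 ⇐ acetylation of (R)-alcohol 8 ⇐ CBS reduction of 3-butanoyl butenolide 7.
2. 7 ⇐ late C3–C1′ union of two similar-sized pieces: C3-metalated bromo-ylidene butenolide 4 (C5 core) + Weinreb amide 6 (C4 side chain).
3. 4 ⇐ anti (5-exo-dig) bromolactonisation of enynoic acid 3. This is the only ring-forming step of the route and it sets the 5E geometry.
4. 3 ⇐ one-carbon homologation of lactol 2 ⇐ photooxygenation of 4-bromofurfural 1. The furan ring is sacrificed; it serves as the template that fixes the cis C3=C4 geometry and the Br position.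
5. 6 ⇐ butanoyl chloride 5.

## Route

All work from step 3 onward is done under amber light, because the 5E isomer can photoisomerise to 5Z.

**Step 1**
Reactants: 1, 4-bromofuran-2-carbaldehyde
Product: 2, 4-bromo-5-hydroxyfuran-2(5H)-one (racemic lactol; this centre is destroyed in step 2)
Conditions: O2, rose bengal (1 mol %), visible hν, MeOH, 0 °C
Reagents that add atoms: dioxygen, O=O
Why: Schenck-type [4+2] photooxygenation of a furfural; the endoperoxide loses the formyl carbon as methyl formate, so the former C2 becomes the lactone C=O and C5 becomes the lactol carbon next to C–Br.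

**Step 2**
Reactants: 2
Product: 3, (2E)-3-bromopent-2-en-4-ynoic acid (CO2H and ethynyl cis)
Conditions: t-BuOK (2.2 equiv), dimethyl (diazomethyl)phosphonate, THF, −78 → 0 °C; then aq. citric acid
Reagents that add atoms: dimethyl (diazomethyl)phosphonate, COP(=O)(OC)C=[N+]=[N-] (delivers one carbon)
Why: base opens the lactol to the cis aldehyde–carboxylate and Seyferth–Gilbert homologation converts CHO into C≡CH; the alkene geometry is inherited from the ring.

**Step 3**
Reactants: 3
Product: 4, (5E)-4-bromo-5-(bromomethylidene)furan-2(5H)-one
Conditions: NBS (1.1 equiv), KHCO3, cat. Bu4NOH, CH2Cl2/H2O, 0 °C, dark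
Reagents that add atoms: N-bromosuccinimide, O=C1CCC(=O)N1Br
Why: bromolactonisation of a terminal alkynoic acid; Br+ adds to the terminal carbon and the carboxylate attacks the internal carbon anti (5-exo-dig), which places the exocyclic Br trans to the ring O (5E).

**Step 4**
Reactants: 5, butanoyl chloride
Product: 6, N-methoxy-N-methylbutanamide
Conditions: MeNH(OMe)·HCl, pyridine, CH2Cl2, 0 °C → rt
Reagents that add atoms: N,O-dimethylhydroxylamine hydrochloride, CNOC.Cl
Why: acyl substitution to the Weinreb amide, which stops cleanly at the ketone in step 5.

**Step 5** (key fragment coupling)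
Reactants: 4 and 6
Product: 7, (5E)-4-bromo-5-(bromomethylidene)-3-butanoylfuran-2(5H)-one
Conditions: TMPMgCl·LiCl (1.1 equiv), THF, −78 °C, 30 min; then 6, −78 → −20 °C; aq. NH4Cl
Reagents that add atoms: none (only 4 and 6)
Why: carbonyl-directed C3–H magnesiation with a Knochel–Hauser base, by analogy with C3 metalation of coumarins and related unsaturated lactones, followed by Weinreb ketone synthesis. The ring prevents β-elimination of the C4–Br, and the hindered amide base does not add to C4 or C6. This step has no direct precedent on this substrate.

**Step 6**
Reactants: 7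
Product: 8, (5E)-4-bromo-5-(bromomethylidene)-3-[(1R)-1-hydroxybutyl]furan-2(5H)-one
Conditions: (S)-Me-CBS (20 mol %), catecholborane (1.5 equiv), toluene/CH2Cl2, −78 °C; MeOH quench, pH 7 buffer
Reagents that add atoms: none
Why: Corey–Bakshi–Shibata reduction; the alkenyl (butenolide) group acts as the large substituent and n-propyl as the small one, so the (S)-catalyst delivers hydride to give the (R)-carbinol (same sense as acetophenone → (R)-1-phenylethanol). Low temperature keeps the reduction 1,2-selective.

**Step 7**
Reactants: 8
Product: 9, (1R)-1-[(5E)-4-bromo-5-(bromomethylidene)-2-oxo-2,5-dihydrofuran-3-yl]butyl acetate (acetoxyfimbrolide, as drawn)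
Conditions: Ac2O (1.5 equiv), Sc(OTf)3 (2 mol %), MeCN, −20 °C, dark
Reagents that add atoms: acetic anhydride, CC(=O)OC(C)=O
Why: Lewis-acid-catalysed O-acetylation; no bond to the stereocentre is broken, and avoiding nucleophilic amines protects the C4–Br and the 5E alkene from addition–elimination.

## Compound list

1 | 4-bromofuran-2-carbaldehyde | O=Cc1cc(Br)co1 | starting material
2 | 4-bromo-5-hydroxyfuran-2(5H)-one | O=C1C=C(Br)C(O)O1 | intermediate
3 | (2E)-3-bromopent-2-en-4-ynoic acid | C#C/C(Br)=C\C(O)=O | intermediate
4 | (5E)-4-bromo-5-(bromomethylidene)furan-2(5H)-one | O=C1C=C(Br)/C(=C\Br)O1 | intermediate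
5 | butanoyl chloride | CCCC(Cl)=O | starting material
6 | N-methoxy-N-methylbutanamide | CCCC(=O)N(C)OC | intermediate
7 | (5E)-4-bromo-5-(bromomethylidene)-3-butanoylfuran-2(5H)-one | CCCC(=O)C1=C(Br)/C(=C\Br)OC1=O | intermediate
8 | (5E)-4-bromo-5-(bromomethylidene)-3-[(1R)-1-hydroxybutyl]furan-2(5H)-one | CCC[C@@H](O)C1=C(Br)/C(=C\Br)OC1=O | intermediate
9 | (1R)-1-[(5E)-4-bromo-5-(bromomethylidene)-2-oxo-2,5-dihydrofuran-3-yl]butyl acetate | CCC[C@@H](OC(C)=O)C1=C(Br)/C(=C\Br)OC1=O | target

## Step count

Total steps: 7.
Longest linear sequence: 6 (1 → 2 → 3 → 4 → 7 → 8 → 9). The side-chain branch (5 → 6) joins at step 5.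

## Steps most likely to fail, with fallbacks

1. **Step 5 (C3 metalation and acylation of the polyhalogenated dienyl lactone).** Competing C6–H metalation or self-condensation could intervene. Fallback: attach the butanoyl group at the furan stage instead. 3,4-Dibromofuran is 2-formylated (LDA, DMF) and protected as the dioxolane; acetal-directed Br/Li exchange at C3 and reaction with 6 gives the furyl ketone. Noyori transfer hydrogenation, acetylation and acetal removal follow, and the same photooxygenation, homologation and NBS sequence is then run with the side chain already in place.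

2. **Step 6 (CBS reduction of the doubly activated ketone).** Conjugate reduction with loss of the C4–Br, or erosion of ee, is possible. Fallback: reverse the polarity. Quench the C3-magnesium species from step 5 with DMF to give the 3-formyl butenolide, then carry out a catalytic asymmetric n-propyl transfer (Pr2Zn with a chiral amino-alcohol catalyst such as MIB) and trap the zinc alkoxide with Ac2O to give 9 directly.

3. **Step 2 (Seyferth–Gilbert homologation on the lactol/enal).** Conjugate additions or cis → trans isomerisation of the open aldehyde-acid could lower the yield. Fallback: make acid 3 from 3-bromofuran-2-carbaldehyde through its tosylhydrazone. Thermal generation of the 2-furylcarbene opens the ring to (E)-3-bromopent-2-en-4-ynal, and Pinnick oxidation gives 3.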